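**Plan**

1. Atom names: C-a is the O–CH methine, C-b the ring-fusion CH next to CMe2, and C-c the CH that carries the hydroxyisobutyl arm. Ring A is the pyran on quinolinone A (it contains CMe2); ring B is the pyran on quinolinone B.
2. Retrosynthetic cuts, in order: the O–CMe2 and C-a–C-b bonds of ring A together (retro hetero-Diels–Alder); the C-a–O bond to quinolinone B; one CH3–C(OH) bond; the C-c–C-3 bond of quinolinone B (retro-Michael); the formyl C–C bond on quinolinone A.
3. Enabling feature: C-a lies between C-3 of quinolinone A and the ether oxygen of quinolinone B. As the methylidene carbon of a 3-(aryloxymethylidene)quinoline-2,4-dione it ends the 1-oxadiene O=C4–C3=C-a, and the isobutenyl C=C (C-b=CMe2) sits on C-c, five bonds away through O, C-4 and C-3 of quinolinone B.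
4. Forward order: a Michael addition joins quinolinone B to the C8 chain; methyl addition makes the tertiary alcohol; quinolinone A is formylated separately; condensation of the two halves closes ring B (through the tether) and ring A (the cycloadduct) in one flask and gives the target.
5. Stereochemistry: C-c is set by a chiral primary-diamine catalyst in step 1. In step 4, C-b is relayed from C-c by allylic 1,3-strain and C-a by the endo transition state of the cycloaddition.

Key step: step 4

Assumption: the sense of induction of the diamine in step 1 is taken over from the analogous additions to β-aryl enones ((R,R)-diamine gives the (R) adduct); should the opposite sense be found, the (S,S)-diamine is used and nothing else changes.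

**Step 1**
Reactants: 1 4-hydroxy-1-methylquinolin-2(1H)-one; 2 (3E)-6-methylhepta-3,5-dien-2-one
Product: 3 4-hydroxy-1-methyl-3-[(4R)-2-methyl-6-oxohept-2-en-4-yl]quinolin-2(1H)-one (drawn in the open keto form; in equilibrium with its cyclic hemiketal)
Conditions: (1R,2R)-1,2-diphenylethane-1,2-diamine (10 mol%), AcOH, THF, rt
Reagents that add atoms: none
Why: Primary-amine iminium catalysis of the warfarin-type Michael addition, in which C-3 of the vinylogous acid 1 attacks the β-carbon of the dienone iminium ion (the δ-carbon is blocked by its two methyl groups) and the second, protonated amino group of the catalyst steers the nucleophile to one face, which should set the (R) centre.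

**Step 2**
Reactants: 3 4-hydroxy-1-methyl-3-[(4R)-2-methyl-6-oxohept-2-en-4-yl]quinolin-2(1H)-one
Product: 4 4-hydroxy-3-[(4R)-6-hydroxy-2,6-dimethylhept-2-en-4-yl]-1-methylquinolin-2(1H)-one
Conditions: MeMgBr (4 equiv), CeCl3, THF, −78 → 0 °C; aq NH4Cl
Reagents that add atoms: methylmagnesium bromide, C[Mg]Br
Why: Cerium-modified Grignard addition to the methyl ketone, in which the first equivalent deprotonates the acidic 4-OH (this opens the hemiketal and leaves the quinolinone as an unreactive enolate), so the further equivalents should add only to the ketone, while the stereocentre, which is not α to the carbonyl, stays untouched.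

**Step 3**
Reactants: 1 4-hydroxy-1-methylquinolin-2(1H)-one
Product: 6 4-hydroxy-1-methyl-2-oxo-1,2-dihydroquinoline-3-carbaldehyde, via dichloromethyl quinolinone 5 (not isolated)
Conditions: CHCl3, aq NaOH, 65 °C; then aq HCl to pH 2
Reagents that add atoms: chloroform, ClC(Cl)Cl; sodium hydroxide (aqueous, supplies the formyl oxygen), [Na+].[OH-]
Why: Reimer–Tiemann formylation, in which dichlorocarbene from CHCl3 and NaOH is captured by C-3 of the enolate of 1, the only nucleophilic carbon, and hydrolysis of the dichloromethyl group should give the chelated aldehyde.

**Step 4**
Reactants: 6 4-hydroxy-1-methyl-2-oxo-1,2-dihydroquinoline-3-carbaldehyde (1.2 equiv); 4 4-hydroxy-3-[(4R)-6-hydroxy-2,6-dimethylhept-2-en-4-yl]-1-methylquinolin-2(1H)-one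
Product: 9 the target (cis-fused bis-pyranoquinolinone; C-a S, C-b R, C-c R), via methoxymethylidene dione 7 (not isolated), via aryloxymethylidene dione 8 (not isolated)
Conditions: 6, HC(OMe)3 (5 equiv), PPTS (10 mol%), PhMe, 60 °C, then evaporation; then 4, PPTS (10 mol%), 5 Å MS, PhMe, 80–100 °C
Reagents that add atoms: none
Why: Proposed new method: the orthoformate turns the chelated aldehyde 6 into the vinylogous ester 7, acid-catalysed addition–elimination at its methylidene carbon exchanges methoxy for the acidic 4-OH of 4 (C-3 of 4 is blocked, so only oxygen can attack; methanol is taken up by the sieves), and the resulting 8, a 1-oxadiene O=C4–C3=CH–OAr held five bonds from the isobutenyl C=C, should undergo an intramolecular inverse-electron-demand hetero-Diels–Alder addition that is irreversible and so pulls the unfavourable exchange through. The closest known reaction types are the one-flask condensation of salicylaldehydes, unsaturated alcohols and an orthoformate to alkoxy-o-quinone methides that cyclise by intramolecular hetero-Diels–Alder addition, and the domino Knoevenagel/hetero-Diels–Alder reaction of alkylidene diones derived from 4-hydroxyquinolinones; a vinylogous acid as the oxygen partner is the new element. Ring B closes through the tether as a six-membered ring (both reacting π bonds exo to it), and ring A is the dihydropyran of the cycloadduct itself, formed by C–C bonding at the alkene CH and C–O bonding at the dimethyl-substituted carbon. C-b is controlled by C-c, because allylic 1,3-strain with the (Z)-methyl keeps H-c in the alkene plane, the tethered diene can reach only the face on which quinolinone B lies, and the hydroxyisobutyl arm ends up trans to the C-b–CMe2 bond; C-a is controlled by the endo transition state with the aryloxy group outside, which gives the cis ring fusion and lets the C-a–O bond (on ring A) and the side chain (on ring B) stand pseudo-axial, clear of the two lactam carbonyls. The step needs the C-4 ketone oxygen rather than the lactam oxygen as diene terminus (the ketone is the more electron-poor enone and its use restores the aromatic 2-quinolinone), the regiochemistry shown (fixed by the tether length and by the tertiary cationic character at CMe2), and survival of the tertiary alcohol (only PPTS is used and the orthoformate is removed before 4 is added).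

**Compound list**

1 | 4-hydroxy-1-methylquinolin-2(1H)-one | Cn1c(=O)cc(O)c2ccccc21 | starting material
2 | (3E)-6-methylhepta-3,5-dien-2-one | CC(=O)/C=C/C=C(C)C | starting material
3 | 4-hydroxy-1-methyl-3-[(4R)-2-methyl-6-oxohept-2-en-4-yl]quinolin-2(1H)-one (open keto form) | Cn1c(=O)c([C@@H](C=C(C)C)CC(C)=O)c(O)c2ccccc21 | intermediate
4 | 4-hydroxy-3-[(4R)-6-hydroxy-2,6-dimethylhept-2-en-4-yl]-1-methylquinolin-2(1H)-one | Cn1c(=O)c([C@@H](C=C(C)C)CC(C)(C)O)c(O)c2ccccc21 | intermediate
5 | 3-(dichloromethyl)-4-hydroxy-1-methylquinolin-2(1H)-one (not isolated) | Cn1c(=O)c(C(Cl)Cl)c(O)c2ccccc21 | intermediate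
6 | 4-hydroxy-1-methyl-2-oxo-1,2-dihydroquinoline-3-carbaldehyde | Cn1c(=O)c(C=O)c(O)c2ccccc21 | intermediate
7 | (3Z)-3-(methoxymethylidene)-1-methylquinoline-2,4(1H,3H)-dione (not isolated; the geometric isomers interconvert) | CO/C=C1\C(=O)N(C)c2ccccc2C1=O | intermediate
8 | (3Z)-3-({[3-((4R)-6-hydroxy-2,6-dimethylhept-2-en-4-yl)-1-methyl-2-oxo-1,2-dihydroquinolin-4-yl]oxy}methylidene)-1-methylquinoline-2,4(1H,3H)-dione (not isolated; aryloxy group anti to the C-4 ketone) | Cn1c(=O)c([C@@H](C=C(C)C)CC(C)(C)O)c(O/C=C3\C(=O)N(C)c4ccccc4C3=O)c2ccccc21 | intermediate
9 | CNP0202276.1: two N-methylquinolin-2-one units, each fused at C-3/C-4–O to a dihydropyran; ring A = O–CMe2–C-b–C-a–C3=C4 of quinolinone A, ring B = O–C-a–C-b–C-c–C3=C4 of quinolinone B; C-a (S), C-b (R), C-c (R) with CH2C(CH3)2OH; H-a and H-b cis, side chain trans to the C-b–CMe2 bond | Cn1c(=O)c2c(c3ccccc31)OC(C)(C)[C@H]1[C@@H]2Oc2c(c(=O)n(C)c3ccccc23)[C@@H]1CC(C)(C)O | target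

**Step count and risks**

Total step count: 4. Longest linear sequence: 3 steps (steps 1, 2 and 4); step 3 supplies the second half.

Steps most likely to fail:

1. Step 4 (proposed new method). The oxygen exchange at the methylidene carbon may not take place, the cycloaddition may run through the lactam oxygen, or the ring fusion may close trans. A trans-fused isomer could first be tried for equilibration under acid, since the C-a–O bond can ionise reversibly. Fallback by known chemistry, which closes ring B instead of ring A in the cycloaddition: it sets out from 1 and comes back at 9. Knoevenagel condensation/oxa-6π-electrocyclisation of 1 with 3-methylbut-2-enal (pyridine, heat) should give N-methylflindersine F1. A second portion of 1 is then condensed with 3-hydroxy-3-methylbutanal in the presence of excess F1 (ethylenediammonium diacetate, MeCN, 60 °C). The alkylidene dione F2 formed in the flask should be trapped as the heterodiene by the pyran C=C of F1 in a domino Knoevenagel/intermolecular hetero-Diels–Alder reaction. Suprafacial addition to the ring alkene guarantees the cis ring fusion, and the oxygen adds at the carbon that bears quinolinone A. This should give 9 as a racemate together with its enantiomer F3, possibly beside the C-c epimer. Separation of diastereomers on silica and of enantiomers by preparative HPLC on a chiral stationary phase would then give 9.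

2. Step 1. The risks are poor facial selectivity at the iminium ion and competing 1,6-addition to the dienone. Fallback with secondary-amine iminium catalysis on an enal: it sets out from 1 and comes back at 4, so step 2 is bypassed. Addition of 1 to (2E)-5-methylhexa-2,4-dienal with a diphenylprolinol trimethylsilyl ether (enantiomer chosen to give the 4R centre) and PhCO2H in CH2Cl2 should give the lactol F4 as a mixture of anomers. Oxidation with PhI(OAc)2 and catalytic TEMPO should give the enol lactone F5. Excess MeMgBr in THF should open the lactone by double addition to the tertiary alcohol and free the 4-hydroxy group, giving 4.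

3. Step 3. The risks are low conversion of the carbene formylation and further reaction of the carbene with the product. Fallback by aminomethylenation and hydrolysis: it sets out from 1 and comes back at 6. Treatment of 1 with N,N-dimethylformamide dimethyl acetal (PhMe, 80 °C) should give the enaminone F6. Hydrolysis with aqueous NaOH followed by acidification should release 6.

**Further compounds**

F1 | step 4 | N-methylflindersine (2,2,6-trimethyl-2H-pyrano[3,2-c]quinolin-5(6H)-one) | Cn1c(=O)c2c(OC(C)(C)C=C2)c2ccccc21
F2 | step 4 | 3-(3-hydroxy-3-methylbutylidene)-1-methylquinoline-2,4(1H,3H)-dione (interconverting geometric isomers, formed in the flask) | CC(C)(O)CC=C1C(=O)N(C)c2ccccc2C1=O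
F3 | step 4 | enantiomer of 9 | Cn1c(=O)c2c(c3ccccc31)OC(C)(C)[C@@H]1[C@H]2Oc2c(c(=O)n(C)c3ccccc23)[C@H]1CC(C)(C)O
F4 | step 1 | (4R)-2-hydroxy-6-methyl-4-(2-methylprop-1-en-1-yl)-3,4-dihydro-2H-pyrano[3,2-c]quinolin-5(6H)-one (both C-2 epimers) | Cn1c(=O)c2c(c3ccccc31)OC(O)C[C@@H]2C=C(C)C
F5 | step 1 | (4R)-6-methyl-4-(2-methylprop-1-en-1-yl)-3,4-dihydro-2H-pyrano[3,2-c]quinoline-2,5(6H)-dione | Cn1c(=O)c2c(c3ccccc31)OC(=O)C[C@@H]2C=C(C)C
F6 | step 3 | 3-[(dimethylamino)methylidene]-1-methylquinoline-2,4(1H,3H)-dione | CN(C)C=C1C(=O)N(C)c2ccccc2C1=O
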